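Ring C is opened at C3–C4. C4 is a methine that carries only rings A and D, and H-4 is cis to the 3-hydroxyl, which is the retron of a syn hydroboration of a C3=C4 olefin; C4 can therefore be masked as the internal carbon of a 1,1-diarylethylene. The precursor is the (S)-1-arylallyl ether of a 2-(1-arylvinyl)phenol, whose single stereocenter (C2) is set by Ir-catalysed asymmetric allylic etherification. Ring-closing olefin metathesis joins C3 to C4 and closes ring C as a 2,4-diaryl-2H-chromene; one hydroboration then relays C2 to both C3 and C4, and hydrogenolysis of five benzyl ethers gives the target.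

Key step: step 8

Assumption: the sense of induction in step 7 is taken by analogy with cinnamyl carbonates and aryloxides, the (Sa,S,S)-ligand leading to the (S)-ether; if the analogy does not hold, the (Ra,R,R)-ligand is used instead.

Step 1
Reactants: 1 2-methoxybenzene-1,3-diol (2-methoxyresorcinol); 2 benzyl bromide
Product: 3 1,3-bis(benzyloxy)-2-methoxybenzene
Conditions: BnBr (2.2 equiv), K2CO3, DMF, 60 °C
Reagents that add atoms: benzyl bromide (2), BrCc1ccccc1
Why: Double Williamson etherification (SN2 of the phenoxides on benzyl bromide) masks both hydroxyls of ring D as hydrogenolysable benzyl ethers; no stereocenter.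

Step 2
Reactants: 3 1,3-bis(benzyloxy)-2-methoxybenzene; 4 N-bromosuccinimide
Product: 5 1,3-bis(benzyloxy)-4-bromo-2-methoxybenzene
Conditions: NBS (1.0 equiv), MeCN, 0 °C to rt
Reagents that add atoms: N-bromosuccinimide (4), O=C1CCC(=O)N1Br
Why: Electrophilic aromatic bromination should go to C4, para to one benzyloxy group and ortho to the other, because the flanked 2-methoxy group is twisted out of conjugation and C5 is meta to both benzyloxy donors; C4 and C6 are equivalent, so a single monobromide is expected.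

Step 3
Reactants: 5 1,3-bis(benzyloxy)-4-bromo-2-methoxybenzene; 6 1-[4-(benzyloxy)-2-hydroxyphenyl]ethan-1-one
Product: 8 5-(benzyloxy)-2-{1-[2,4-bis(benzyloxy)-3-methoxyphenyl]ethenyl}phenol, via tertiary 1,1-diarylethanol 7 (not isolated)
Conditions: 5, n-BuLi, THF, −78 °C; anhydrous CeCl3, −78 °C; sodium salt of 6 (NaH, THF), −78 to 0 °C; then 2 M aq. HCl, rt
Reagents that add atoms: none
Why: Br–Li exchange and transmetalation to the weakly basic organocerium should allow 1,2-addition to the enolisable, phenoxide-deactivated ketone, and the tertiary diarylcarbinol should lose water on acidification by E1 elimination through a cation stabilised by ortho and para oxygen on both rings (organocerium addition followed by dehydration); no stereocenter remains.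

Step 4
Reactants: 9 caffeic acid, (E)-3-(3,4-dihydroxyphenyl)prop-2-enoic acid; 2 benzyl bromide
Product: 10 benzyl (E)-3-[3,4-bis(benzyloxy)phenyl]prop-2-enoate
Conditions: BnBr (3.3 equiv), K2CO3, DMF, 60 °C
Reagents that add atoms: benzyl bromide (2), BrCc1ccccc1
Why: The carboxylate and both phenoxides are alkylated by SN2 (Williamson etherification and carboxylate alkylation) without touching the (E)-olefin.

Step 5
Reactants: 10 benzyl (E)-3-[3,4-bis(benzyloxy)phenyl]prop-2-enoate
Product: 11 (E)-3-[3,4-bis(benzyloxy)phenyl]prop-2-en-1-ol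
Conditions: DIBAL-H (2.5 equiv), CH2Cl2, −78 °C; Rochelle salt work-up
Reagents that add atoms: none
Why: DIBAL-H 1,2-reduction of the α,β-unsaturated ester at low temperature should give the (E)-allylic alcohol without conjugate reduction, and the benzyl alcohol released is removed by chromatography.

Step 6
Reactants: 11 (E)-3-[3,4-bis(benzyloxy)phenyl]prop-2-en-1-ol; 12 methyl chloroformate
Product: 13 (E)-3-[3,4-bis(benzyloxy)phenyl]prop-2-en-1-yl methyl carbonate
Conditions: ClCO2Me, pyridine, CH2Cl2, 0 °C
Reagents that add atoms: methyl chloroformate (12), COC(=O)Cl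
Why: O-Acylation with the chloroformate converts the alcohol into the allylic methyl carbonate, the leaving group needed for metal-allyl ionisation in step 7.

Step 7
Reactants: 8 5-(benzyloxy)-2-{1-[2,4-bis(benzyloxy)-3-methoxyphenyl]ethenyl}phenol; 13 (E)-3-[3,4-bis(benzyloxy)phenyl]prop-2-en-1-yl methyl carbonate
Product: 14 (S)-4-(benzyloxy)-2-({1-[3,4-bis(benzyloxy)phenyl]prop-2-en-1-yl}oxy)-1-{1-[2,4-bis(benzyloxy)-3-methoxyphenyl]ethenyl}benzene
Conditions: 8, LiHMDS (1.0 equiv), THF; [Ir(cod)Cl]2 (2 mol %), (Sa)-O,O′-(1,1′-binaphthyl-2,2′-diyl) N,N-bis[(S)-1-phenylethyl]phosphoramidite (4 mol %), pre-activated with n-PrNH2; THF, rt to 40 °C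
Reagents that add atoms: none
Why: Ir-catalysed asymmetric allylic etherification: the cyclometalated Ir–phosphoramidite ionises the linear carbonate to an allyl complex that the lithium phenoxide should attack at the aryl-substituted terminus to give the branched ether, the chiral ligand fixing C2 as (S).

Step 8
Reactants: 14 (S)-4-(benzyloxy)-2-({1-[3,4-bis(benzyloxy)phenyl]prop-2-en-1-yl}oxy)-1-{1-[2,4-bis(benzyloxy)-3-methoxyphenyl]ethenyl}benzene
Product: 15 (2S)-7-(benzyloxy)-2-[3,4-bis(benzyloxy)phenyl]-4-[2,4-bis(benzyloxy)-3-methoxyphenyl]-2H-chromene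
Conditions: second-generation Hoveyda–Grubbs catalyst (10 mol %), 1,4-benzoquinone (10 mol %), CH2Cl2 (5 mM), 40 °C, argon sparge, exclusion of light
Reagents that add atoms: none
Why: The Ru alkylidene should initiate at the monosubstituted vinyl group on C2, and the resulting Ru=C3 alkylidene should undergo intramolecular [2+2] cycloaddition and cycloreversion with the 1,1-diarylethylene, whose internal carbon becomes C4, so that the C3=C4 bond forms and ethylene is lost. The closest known reaction type is ring-closing olefin metathesis of aryl allyl ethers bearing an ortho alk-1-en-2-yl group to 4-substituted 2H-chromenes. Ring C is closed as a six-membered ring with the new olefin endocyclic, the closure being driven by loss of ethylene. No new stereocenter is created; C2 is carried through untouched under neutral conditions, and C3 and C4 are set together in step 9. The step needs ring closure to win over intermolecular dimerisation and over Ru–H isomerisation of the allyl ether: the gem-diaryl olefin cannot homodimerise and so reacts only intramolecularly, high dilution disfavours coupling through the vinyl group, and benzoquinone scavenges Ru–H species. Low temperature and exclusion of light guard C2 against reversible oxa-6π ring opening of the 2H-chromene.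

Step 9
Reactants: 15 (2S)-7-(benzyloxy)-2-[3,4-bis(benzyloxy)phenyl]-4-[2,4-bis(benzyloxy)-3-methoxyphenyl]-2H-chromene; 16 borane–tetrahydrofuran complex; 17 hydrogen peroxide
Product: 19 (2R,3S,4S)-7-(benzyloxy)-2-[3,4-bis(benzyloxy)phenyl]-4-[2,4-bis(benzyloxy)-3-methoxyphenyl]-3,4-dihydro-2H-chromen-3-ol, via C3 alkylborane 18 (not isolated)
Conditions: BH3·THF (3 equiv), THF, 0 °C to rt; then 3 M NaOH, 30% H2O2, 0 °C to rt
Reagents that add atoms: borane–tetrahydrofuran complex (16), [BH3-][O+]1CCCC1 (boron of 18); hydrogen peroxide (17), OO (oxygen at C3)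
Why: Hydroboration–oxidation: BH3 should add syn across C3=C4 with boron at C3 (the less substituted carbon, remote from the diaryl-stabilised C4) on the face anti to the C2 aryl group, and oxidation with retention should give the 3-OH trans to the 2-aryl group and cis to H-4, so that C2 sets both C3 and C4 in one event with all three substituents equatorial.

Step 10
Reactants: 19 (2R,3S,4S)-7-(benzyloxy)-2-[3,4-bis(benzyloxy)phenyl]-4-[2,4-bis(benzyloxy)-3-methoxyphenyl]-3,4-dihydro-2H-chromen-3-ol
Product: 20 (2R,3S,4R)-2-(3,4-dihydroxyphenyl)-4-(2,4-dihydroxy-3-methoxyphenyl)-3,4-dihydro-2H-chromene-3,7-diol (CNP0124388.1)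
Conditions: H2 (1 atm), 20% Pd(OH)2/C, THF–MeOH, rt
Reagents that add atoms: none
Why: Catalytic hydrogenolysis of the five O-benzyl ethers under neutral conditions at room temperature should leave the ring C ether bond, the doubly benzylic C4–H and all three stereocenters untouched. The C4 descriptor changes from S to R only because the priorities of ring D and ring A change on debenzylation.

Compound list
1 | 2-methoxybenzene-1,3-diol (2-methoxyresorcinol) | COc1c(O)cccc1O | starting material
2 | benzyl bromide | BrCc1ccccc1 | starting material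
3 | 1,3-bis(benzyloxy)-2-methoxybenzene | COc1c(OCc2ccccc2)cccc1OCc1ccccc1 | intermediate
4 | N-bromosuccinimide | O=C1CCC(=O)N1Br | starting material
5 | 1,3-bis(benzyloxy)-4-bromo-2-methoxybenzene | COc1c(OCc2ccccc2)ccc(Br)c1OCc1ccccc1 | intermediate
6 | 1-[4-(benzyloxy)-2-hydroxyphenyl]ethan-1-one | CC(=O)c1ccc(OCc2ccccc2)cc1O | starting material
7 | 1-[2,4-bis(benzyloxy)-3-methoxyphenyl]-1-[4-(benzyloxy)-2-hydroxyphenyl]ethan-1-ol (racemic, not isolated) | CC(O)(c1ccc(OCc2ccccc2)cc1O)c1ccc(OCc2ccccc2)c(OC)c1OCc1ccccc1 | intermediate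
8 | 5-(benzyloxy)-2-{1-[2,4-bis(benzyloxy)-3-methoxyphenyl]ethenyl}phenol | C=C(c1ccc(OCc2ccccc2)cc1O)c1ccc(OCc2ccccc2)c(OC)c1OCc1ccccc1 | intermediate
9 | caffeic acid, (E)-3-(3,4-dihydroxyphenyl)prop-2-enoic acid | OC(=O)/C=C/c1ccc(O)c(O)c1 | starting material
10 | benzyl (E)-3-[3,4-bis(benzyloxy)phenyl]prop-2-enoate | O=C(/C=C/c1ccc(OCc2ccccc2)c(OCc2ccccc2)c1)OCc1ccccc1 | intermediate
11 | (E)-3-[3,4-bis(benzyloxy)phenyl]prop-2-en-1-ol | OC/C=C/c1ccc(OCc2ccccc2)c(OCc2ccccc2)c1 | intermediate
12 | methyl chloroformate | COC(=O)Cl | starting material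
13 | (E)-3-[3,4-bis(benzyloxy)phenyl]prop-2-en-1-yl methyl carbonate | COC(=O)OC/C=C/c1ccc(OCc2ccccc2)c(OCc2ccccc2)c1 | intermediate
14 | (S)-4-(benzyloxy)-2-({1-[3,4-bis(benzyloxy)phenyl]prop-2-en-1-yl}oxy)-1-{1-[2,4-bis(benzyloxy)-3-methoxyphenyl]ethenyl}benzene | C=C[C@H](Oc1cc(OCc2ccccc2)ccc1C(=C)c1ccc(OCc2ccccc2)c(OC)c1OCc1ccccc1)c1ccc(OCc2ccccc2)c(OCc2ccccc2)c1 | intermediate
15 | (2S)-7-(benzyloxy)-2-[3,4-bis(benzyloxy)phenyl]-4-[2,4-bis(benzyloxy)-3-methoxyphenyl]-2H-chromene | COc1c(OCc2ccccc2)ccc(C2=C[C@@H](c3ccc(OCc4ccccc4)c(OCc4ccccc4)c3)Oc3cc(OCc4ccccc4)ccc32)c1OCc1ccccc1 | intermediate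
16 | borane–tetrahydrofuran complex | [BH3-][O+]1CCCC1 | starting material
17 | hydrogen peroxide | OO | starting material
18 | {7-(benzyloxy)-2-[3,4-bis(benzyloxy)phenyl]-4-[2,4-bis(benzyloxy)-3-methoxyphenyl]-3,4-dihydro-2H-chromen-3-yl}borane, boron trans to the 2-aryl and 4-aryl groups (not isolated) | COc1c(OCc2ccccc2)ccc([C@@H]2c3ccc(OCc4ccccc4)cc3O[C@H](c3ccc(OCc4ccccc4)c(OCc4ccccc4)c3)[C@H]2B)c1OCc1ccccc1 | intermediate
19 | (2R,3S,4S)-7-(benzyloxy)-2-[3,4-bis(benzyloxy)phenyl]-4-[2,4-bis(benzyloxy)-3-methoxyphenyl]-3,4-dihydro-2H-chromen-3-ol | COc1c(OCc2ccccc2)ccc([C@@H]2c3ccc(OCc4ccccc4)cc3O[C@H](c3ccc(OCc4ccccc4)c(OCc4ccccc4)c3)[C@H]2O)c1OCc1ccccc1 | intermediate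
20 | (2R,3S,4R)-2-(3,4-dihydroxyphenyl)-4-(2,4-dihydroxy-3-methoxyphenyl)-3,4-dihydro-2H-chromene-3,7-diol | COc1c(O)ccc([C@@H]2c3ccc(O)cc3O[C@H](c3ccc(O)c(O)c3)[C@H]2O)c1O | target

Total step count: 10. Longest linear sequence: 7 steps (steps 1, 2, 3, 7, 8, 9, 10, or equally steps 4, 5, 6, 7, 8, 9, 10).

Steps most likely to fail

Step 8. Metathesis at the hindered gem-diaryl olefin may be slow, so that coupling through the vinyl group or isomerisation of the allyl ether takes over. Forcing the temperature may erode C2 through reversible ring opening of the 2H-chromene. The fallback sets out from 14. Lemieux–Johnson oxidation (OsO4 cat., NaIO4, 2,6-lutidine, dioxane–water) would cleave both terminal methylene groups to give (R)-2-[3,4-bis(benzyloxy)phenyl]-2-{5-(benzyloxy)-2-[2,4-bis(benzyloxy)-3-methoxybenzoyl]phenoxy}acetaldehyde F1, used crude because its α-stereocenter is labile. An intramolecular McMurry coupling with low-valent titanium (TiCl3(DME)1.5, Zn–Cu couple, DME, reflux, slow addition) would then join the aldehyde and ketone carbons into the C3=C4 olefin. The fallback comes back to the route at 15.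

Step 7. Attack of the hindered ortho-substituted phenoxide may be slow, which would give the catalyst time to re-ionise the electron-rich branched aryl ether, with loss of branched selectivity and of enantiomeric purity. The fallback makes the O–aryl bond instead of the C2–O bond and sets out from 13 and 5.
- Ir-catalysed allylic hydroxylation of 13 with KHCO3 as the oxygen nucleophile (same Ir–phosphoramidite system) would give (S)-1-[3,4-bis(benzyloxy)phenyl]prop-2-en-1-ol F2, an alcohol that the catalyst does not re-ionise.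
- Br–Li exchange of 5 (n-BuLi, THF, −78 °C), addition to commercial 4-(benzyloxy)-2-fluorobenzonitrile F3 and acidic hydrolysis of the ketimine would give [2,4-bis(benzyloxy)-3-methoxyphenyl][4-(benzyloxy)-2-fluorophenyl]methanone F4.
- Nucleophilic aromatic substitution of the ketone-activated fluoride in F4 by the potassium alkoxide of F2 (KHMDS, THF–DMF, 0 °C) leaves the stereocenter untouched and would give (S)-[4-(benzyloxy)-2-({1-[3,4-bis(benzyloxy)phenyl]prop-2-en-1-yl}oxy)phenyl][2,4-bis(benzyloxy)-3-methoxyphenyl]methanone F5.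
- Wittig methylenation (Ph3PCH3Br, KOtBu, THF) comes back to the route at 14.

Step 9. The C3 borane may ring-open by β-elimination of the ring oxygen as a phenoxide, the hindered trisubstituted olefin may react incompletely, or the facial preference may be weaker than expected. The fallback avoids an organoborane and sets out from 15. Acridinium photoredox anti-Markovnikov hydroacetoxylation (9-mesityl-10-methylacridinium tetrafluoroborate cat., PhSSPh cat., AcOH, 1,2-dichloroethane, 450 nm LEDs) should trap the olefin radical cation with acetate at C3 anti to the C2 aryl group. The diaryl-stabilised C4 radical is then expected to take up hydrogen so that ring D becomes equatorial, giving (2R,3S,4S)-7-(benzyloxy)-2-[3,4-bis(benzyloxy)phenyl]-4-[2,4-bis(benzyloxy)-3-methoxyphenyl]-3,4-dihydro-2H-chromen-3-yl acetate F6. Methanolysis (K2CO3, MeOH) comes back to the route at 19.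

Further compounds
F1 | step 8 | (R)-2-[3,4-bis(benzyloxy)phenyl]-2-{5-(benzyloxy)-2-[2,4-bis(benzyloxy)-3-methoxybenzoyl]phenoxy}acetaldehyde | O=C[C@H](Oc1cc(OCc2ccccc2)ccc1C(=O)c1ccc(OCc2ccccc2)c(OC)c1OCc1ccccc1)c1ccc(OCc2ccccc2)c(OCc2ccccc2)c1
F2 | step 7 | (S)-1-[3,4-bis(benzyloxy)phenyl]prop-2-en-1-ol | C=C[C@H](O)c1ccc(OCc2ccccc2)c(OCc2ccccc2)c1
F3 | step 7 | 4-(benzyloxy)-2-fluorobenzonitrile | N#Cc1ccc(OCc2ccccc2)cc1F
F4 | step 7 | [2,4-bis(benzyloxy)-3-methoxyphenyl][4-(benzyloxy)-2-fluorophenyl]methanone | O=C(c1ccc(OCc2ccccc2)cc1F)c1ccc(OCc2ccccc2)c(OC)c1OCc1ccccc1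
F5 | step 7 | (S)-[4-(benzyloxy)-2-({1-[3,4-bis(benzyloxy)phenyl]prop-2-en-1-yl}oxy)phenyl][2,4-bis(benzyloxy)-3-methoxyphenyl]methanone | C=C[C@H](Oc1cc(OCc2ccccc2)ccc1C(=O)c1ccc(OCc2ccccc2)c(OC)c1OCc1ccccc1)c1ccc(OCc2ccccc2)c(OCc2ccccc2)c1
F6 | step 9 | (2R,3S,4S)-7-(benzyloxy)-2-[3,4-bis(benzyloxy)phenyl]-4-[2,4-bis(benzyloxy)-3-methoxyphenyl]-3,4-dihydro-2H-chromen-3-yl acetate | COc1c(OCc2ccccc2)ccc([C@@H]2c3ccc(OCc4ccccc4)cc3O[C@H](c3ccc(OCc4ccccc4)c(OCc4ccccc4)c3)[C@H]2OC(C)=O)c1OCc1ccccc1
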